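The route rests on cutting two bonds of the target together: O3–C(acetyl) and C5–H (decane chain numbered from the benzylic carbon, C1). The feature exploited is the acyclic anti C3/C5 diol that bears acetate on O3 and a free hydroxyl on O5. The dimethoxybenzene ring on C1 is only a spectator. One samarium-catalysed Evans–Tishchenko reaction with acetaldehyde reduces the C5 ketone, relays the C3 configuration to C5 and leaves the acetyl group on O3. Its precursor is the enantiopure (3S)-3-hydroxy-5-ketone. This is reached in four steps from 3-(3,4-dimethoxyphenyl)propanoic acid by β-keto ester synthesis, asymmetric hydrogenation, Weinreb amidation and pentyl Grignard addition.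

Key step: step 5

Remark on the chemistry: at both carbinol carbons the CIP order is O > C4 > outer chain > H, so the target is 3S,5S and like descriptors mean the anti diol; the 3S centre calls for the (S)-BINAP ligand, because the (R)-ligand turns 3-oxo esters into (R)-3-hydroxy esters and the CIP order is the same here.

Step 1
Reactants: 1 3-(3,4-dimethoxyphenyl)propanoic acid; 2 2,2-dimethyl-1,3-dioxane-4,6-dione (Meldrum's acid)
Product: 4 methyl 5-(3,4-dimethoxyphenyl)-3-oxopentanoate, via acyl Meldrum's acid 3 (not isolated)
Conditions: DCC, DMAP, CH2Cl2, 0 °C → rt; filter, wash with aq KHSO4, concentrate; then MeOH, reflux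
Reagents that add atoms: methanol, CO
Why: Meldrum's acid β-keto ester synthesis: Steglich-type activation of 1 lets the acidic methylene of 2 be C-acylated to 3, and boiling methanol opens 3 with loss of acetone and CO2 to leave the methyl β-keto ester, with no stereocentre formed.

Step 2
Reactants: 4 methyl 5-(3,4-dimethoxyphenyl)-3-oxopentanoate
Product: 5 methyl (3S)-5-(3,4-dimethoxyphenyl)-3-hydroxypentanoate
Conditions: RuCl2[(S)-BINAP] (0.5 mol %), H2 (10 bar), degassed MeOH, 50 °C
Reagents that add atoms: none
Why: Noyori asymmetric hydrogenation: the ketone and ester oxygens of 4 chelate divalent ruthenium, so the (S)-BINAP pocket admits hydride to one ketone face only and should set C3 as S, while the arene and ester stay untouched and methanol matches the methyl ester.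

Step 3
Reactants: 5 methyl (3S)-5-(3,4-dimethoxyphenyl)-3-hydroxypentanoate
Product: 6 (3S)-5-(3,4-dimethoxyphenyl)-3-hydroxy-N-methoxy-N-methylpentanamide
Conditions: MeNH(OMe)·HCl (2 equiv), iPrMgCl (5 equiv), THF, −20 → 0 °C; aq NH4Cl
Reagents that add atoms: N,O-dimethylhydroxylamine hydrochloride, CNOC.Cl
Why: Weinreb amide formation by ester aminolysis with the magnesium amide made in the flask, in which one extra equivalent of iPrMgCl holds the C3 hydroxyl as its alkoxide and the low temperature should leave the C3 centre, which takes no part, intact.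

Step 4
Reactants: 6 (3S)-5-(3,4-dimethoxyphenyl)-3-hydroxy-N-methoxy-N-methylpentanamide; 7 pentylmagnesium bromide (commercial 2.0 M solution in Et2O)
Product: 9 (3S)-1-(3,4-dimethoxyphenyl)-3-hydroxydecan-5-one, via tetrahedral magnesium adduct 8 (not isolated)
Conditions: n-C5H11MgBr (3 equiv), THF, −20 → 0 °C; cold aq NH4Cl
Reagents that add atoms: none
Why: Weinreb ketone synthesis: the first equivalent of 7 deprotonates O3–H and the second adds to the amide to give the N-methoxy-chelated adduct 8, which persists until the quench and so blocks a second addition, with C3 not involved.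

Step 5
Reactants: 9 (3S)-1-(3,4-dimethoxyphenyl)-3-hydroxydecan-5-one; 10 acetaldehyde
Product: 12 (3S,5S)-1-(3,4-dimethoxyphenyl)-5-hydroxydecan-3-yl acetate, via acetaldehyde hemiacetal 11 (not isolated)
Conditions: SmI2 (0.1 M in THF, 20 mol %), 10 (freshly distilled, 8 equiv), THF, −10 °C, Ar; cold pH 7 buffer (NaH2PO4/Na2HPO4); rapid chromatography on neutral silica
Reagents that add atoms: none
Why: Evans–Tishchenko reduction, the known reaction of β-hydroxy ketones with an aldehyde under samarium catalysis: acetaldehyde oxidises SmI2 to the trivalent samarium species that is the working catalyst, this binds O3 of 9, and the O3 alkoxide adds to 10 to give hemiacetal 11. With samarium bridging the hemiacetal oxygen and the C5 carbonyl oxygen, the hemiacetal C–H shifts as hydride to C5 through a chair-like six-membered array (H, acetal C, O3, C3, C4, C5), so the acetal carbon becomes the acetyl C=O on O3 and C5 becomes an alkoxide that leaves as the free O5–H after proton exchange with fresh 9. No ring is closed, because the cyclic array exists only in the transition state. The single new stereocentre, C5, is governed by C3: with the arylethyl chain on C3 and the pentyl chain on C5 both equatorial, only one face of the ketone meets the hydride, which should give 5S, anti to 3S. The step needs 1,3-anti diastereoselectivity and O3-versus-O5 regioselectivity; the first is secured by the C3-anchored chair of this unhindered dialkyl ketone and the second is inherent, since the acyl carbon is bonded to O3 before hydride moves. Low temperature, short contact time and a cold neutral quench should hold back O3-to-O5 acetyl migration and retro-aldol cleavage.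

Compound list
1 | 3-(3,4-dimethoxyphenyl)propanoic acid | COc1ccc(CCC(=O)O)cc1OC | starting material
2 | 2,2-dimethyl-1,3-dioxane-4,6-dione (Meldrum's acid) | CC1(C)OC(=O)CC(=O)O1 | starting material
3 | 5-[3-(3,4-dimethoxyphenyl)-1-hydroxypropylidene]-2,2-dimethyl-1,3-dioxane-4,6-dione (acyl Meldrum's acid, enol form) | CC1(C)OC(=O)C(=C(O)CCc2ccc(OC)c(OC)c2)C(=O)O1 | intermediate
4 | methyl 5-(3,4-dimethoxyphenyl)-3-oxopentanoate | COC(=O)CC(=O)CCc1ccc(OC)c(OC)c1 | intermediate
5 | methyl (3S)-5-(3,4-dimethoxyphenyl)-3-hydroxypentanoate | COC(=O)C[C@H](CCc1ccc(OC)c(OC)c1)O | intermediate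
6 | (3S)-5-(3,4-dimethoxyphenyl)-3-hydroxy-N-methoxy-N-methylpentanamide | CON(C)C(=O)C[C@H](CCc1ccc(OC)c(OC)c1)O | intermediate
7 | pentylmagnesium bromide | CCCCC[Mg]Br | starting material
8 | bis(bromomagnesium) alkoxide of (3S)-1-(3,4-dimethoxyphenyl)-5-[methoxy(methyl)amino]decane-3,5-diol (tetrahedral adduct, C5 undefined) | CCCCCC(O[Mg]Br)(N(C)OC)C[C@H](CCc1ccc(OC)c(OC)c1)O[Mg]Br | intermediate
9 | (3S)-1-(3,4-dimethoxyphenyl)-3-hydroxydecan-5-one | CCCCCC(=O)C[C@H](CCc1ccc(OC)c(OC)c1)O | intermediate
10 | acetaldehyde | CC=O | starting material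
11 | (3S)-1-(3,4-dimethoxyphenyl)-3-(1-hydroxyethoxy)decan-5-one (samarium-bound hemiacetal, drawn neutral, acetal carbon undefined) | CCCCCC(=O)C[C@H](CCc1ccc(OC)c(OC)c1)OC(C)O | intermediate
12 | (3S,5S)-1-(3,4-dimethoxyphenyl)-5-hydroxydecan-3-yl acetate | CCCCC[C@H](O)C[C@H](CCc1ccc(OC)c(OC)c1)OC(C)=O | target

Total step count: 5. Longest linear sequence: 5 steps (1 → 4 → 5 → 6 → 9 → 12).

Steps most likely to fail

Risk 1, step 5. Acetaldehyde may consume itself by aldol or Tishchenko self-reaction and starve the catalyst. The acetyl group may drift from O3 to O5 on the samarium alkoxide or on silica, and retro-aldol cleavage may erode C3. The fallback sets out from 9 and comes back at 12, and it separates reduction from acylation.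
- Hydroxyl-directed Saksena–Evans reduction of 9 with Me4NBH(OAc)3 in MeCN/AcOH at −30 °C should give the anti diol (3S,5S)-1-(3,4-dimethoxyphenyl)decane-3,5-diol F1. Hydride is delivered internally from the O3-bound acyloxyborohydride.
- Exchange with trimethyl orthoacetate (cat. PPTS, CH2Cl2, rt) would tie both oxygens into the cyclic orthoacetate (4S,6S)-4-[2-(3,4-dimethoxyphenyl)ethyl]-2-methoxy-2-methyl-6-pentyl-1,3-dioxane F2.
- Brief hydrolysis of F2 with aqueous AcOH at 0 °C opens it to monoacetates only. These are 12 and its regioisomer (3S,5S)-1-(3,4-dimethoxyphenyl)-3-hydroxydecan-5-yl acetate F3.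
- This path gives up the built-in regiocontrol. The two esters would have to be separated by chromatography, and F3 returned to F1 with K2CO3 in MeOH for another pass.

Risk 2, step 4. The magnesium alkoxide formed first may aggregate and slow the addition. On warming it may trigger retro-aldol cleavage or β-elimination, and early collapse of the adduct would open the way to over-addition. The fallback sets out from 6 and comes back at 9, and it masks O3 so that no alkoxide is present.
- TESCl and imidazole in CH2Cl2 at 0 °C should give (3S)-5-(3,4-dimethoxyphenyl)-N-methoxy-N-methyl-3-(triethylsilyloxy)pentanamide F4.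
- A slight excess of n-C5H11MgBr in THF at 0 °C converts F4 into (3S)-1-(3,4-dimethoxyphenyl)-3-(triethylsilyloxy)decan-5-one F5.
- AcOH/THF/H2O at rt removes the silyl group without base and returns 9.

Risk 3, step 3. The strongly basic magnesium amide may dehydrate the β-hydroxy ester by an E1cB path, or the exchange may stall short of completion. The fallback sets out from 5 and comes back at 6, and it replaces direct aminolysis by hydrolysis and coupling.
- LiOH in THF/H2O at 0 °C should give (3S)-5-(3,4-dimethoxyphenyl)-3-hydroxypentanoic acid F6.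
- Coupling F6 with MeNH(OMe)·HCl using EDC·HCl, HOBt and iPr2NEt in CH2Cl2 gives 6 under near-neutral conditions.

Further compounds
F1 | step 5 | (3S,5S)-1-(3,4-dimethoxyphenyl)decane-3,5-diol | CCCCC[C@H](O)C[C@H](CCc1ccc(OC)c(OC)c1)O
F2 | step 5 | (4S,6S)-4-[2-(3,4-dimethoxyphenyl)ethyl]-2-methoxy-2-methyl-6-pentyl-1,3-dioxane (C2 undefined) | CCCCC[C@H]1C[C@H](CCc2ccc(OC)c(OC)c2)OC(C)(OC)O1
F3 | step 5 | (3S,5S)-1-(3,4-dimethoxyphenyl)-3-hydroxydecan-5-yl acetate | CCCCC[C@H](OC(C)=O)C[C@H](CCc1ccc(OC)c(OC)c1)O
F4 | step 4 | (3S)-5-(3,4-dimethoxyphenyl)-N-methoxy-N-methyl-3-(triethylsilyloxy)pentanamide | CON(C)C(=O)C[C@H](CCc1ccc(OC)c(OC)c1)O[Si](CC)(CC)CC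
F5 | step 4 | (3S)-1-(3,4-dimethoxyphenyl)-3-(triethylsilyloxy)decan-5-one | CCCCCC(=O)C[C@H](CCc1ccc(OC)c(OC)c1)O[Si](CC)(CC)CC
F6 | step 3 | (3S)-5-(3,4-dimethoxyphenyl)-3-hydroxypentanoic acid | OC(=O)C[C@H](CCc1ccc(OC)c(OC)c1)O
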